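(The numbers in the tables are simulated for substances that don't exist; scatter was added.)

- The trap in the earlier runs was that both stood at the same [partner], 0.0888 M, so they could not show the order in partner; I assumed first order, and my reckoning below rests on that.

| flask | substrate | partner | remark | time |
|---|---|---|---|---|
| east | 0.050 M | 0.0888 M | run made earlier |  |
| north-east | 0.15 M | 0.0888 M | run made earlier |  |
| green | 0.074 M | 0.400 M |  | 30 min |
| blue | 0.074 M | 0.0888 M |  | 50 min |

| run | time / min | product / % |
|---|---|---|
| east | 2.00 | 0.8 |
| east | 4.00 | 4.3 |
| east | 6.00 | 6.4 |
| east | 8.00 | 7.6 |
| east | 10.0 | 9.4 |
| north-east | 0.833 | 2.7 |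
| north-east | 1.50 | 1.6 |
| north-east | 3.00 | 3.8 |
| north-east | 5.00 | 4.3 |
| north-east | 10.0 | 9.1 |

(readings scatter by 1 percentage point)

1. the flask that ends with the higher amount of product, in percent of the substrate charged, or "neither" when 2 percentage points or less lies between them (green / blue / neither)
2. final product, as a percentage of the substrate charged, in green
3. final product, as a percentage of the substrate charged, in blue

- the analysis behind the earlier runs scatters by 1 percentage point, standard deviation
- a reading or a percentage of product counts all its forms, free or not

- After 10.0 min the east run read 9.4% and the north-east run 9.1%, though north-east held 3.00 times the [substrate], so I took the reaction as first order in substrate.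
- I carried one number, the first-order loss of substrate per minute divided by [partner], the rate constant per unit of partner: from the mean of those two readings it is 0.109 M⁻¹ min⁻¹, and it carries their scatter.
- For the ceiling I held [partner] at its charge, a pseudo-first-order reckoning, which gave 73.1% in green and 38.4% in blue.
- For the floor I took partner as used one for one with substrate up to that ceiling and held it at the [partner] this left for the whole run, which gave 67.8% in green and 28.1% in blue.
- Green's floor stood higher than blue's ceiling, so I expected green to end ahead.
- The forecast chose green, with green at 65%, below my floor, and blue at 35%, inside my bracket, and it said: “Green is likely higher, but the partner order is the main uncertainty.”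
- The flasks gave green as the winner, with 70.3% in green and 32.4% in blue, both inside my brackets.

    substrate + partner → product + by-product (k = 0.00200 M⁻¹ s⁻¹)
    partner + product ⇌ idle adduct, settled at all times (K = 38.0 M⁻¹)

- Green had not come to rest at 30 min: it held substrate 30% and free partner 75% of its charge, and 0.109 M⁻¹ min⁻¹ on that partner gives a substrate half-life of 21.1 min. For green left until 50 min, the same ceiling and floor give 88.8% and 83.9%, and that flask held 85.2%. By 300 min green reached >99.9% product. Blue held substrate 68% at 50 min, and by 500 min it reached 78.5% product with substrate 21.5%.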